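**Slow loss.** In the blue run Q still stood at 71.4% after 40.0 h, so I wanted one measure of that slowness.

| setting | ochre | teal | blue | flask |
|---|---|---|---|---|
| Q | 0.75 M | 1.1 M | 1.5 M | 1.5 M |
| Z | 2.25 M | 2.25 M | 1.1 M | 2.25 M |
| remark | run made earlier | run made earlier | run made earlier |  |
| time |  |  |  | 30 h |

| run | time / h | Q / % | G / % |
|---|---|---|---|
| ochre | 3.00 | 92.6 | 7.4 |
| ochre | 5.00 | 88.8 | 9.2 |
| ochre | 8.00 | 82.7 | 14.4 |
| ochre | 12.0 | 76.6 | 18.7 |
| ochre | 20.0 | 64.8 | 22.7 |
| ochre | 40.0 | 47.3 | 25.8 |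
| teal | 3.00 | 93.4 | 7.1 |
| teal | 5.00 | 89.5 | 9.6 |
| teal | 8.00 | 82.4 | 14.4 |
| teal | 12.0 | 76.6 | 18.1 |
| teal | 20.0 | 66.3 | 22.7 |
| teal | 40.0 | 50.1 | 26.3 |
| blue | 8.00 | 91.4 | 8.2 |
| blue | 15.0 | 85.3 | 13.1 |
| blue | 20.0 | 82.0 | 14.7 |
| blue | 30.0 | 76.4 | 19.1 |
| blue | 40.0 | 71.4 | 20.4 |

(standard deviation of a reading: 0.5 percentage points)

1. how much Q there is at 30 h, in percent of the Q charged
2. how much G there is at 30 h, in percent of the Q charged
3. how much X there is at 30 h, in percent of the Q charged
4. how much L there is at 30 h, in percent of the Q charged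

- the numbers in the tables scatter with a standard deviation of 0.5 percentage points
- what may be going on: Q + Z -> G; 2 Z -> E; X <-> J; Z + X -> L; Z + G -> X; Z + L -> D

**The measure.** I took the exposure W, the Z concentration summed over time. No other listed step takes Q, so the fraction of Q left is exp(−kW), with k the constant of Q + Z → G. The first blue reading, with Z averaged over its two ends, gave me k = 3.02 × 10⁻⁶ M⁻¹ s⁻¹. For the flask I joined the two ends of Z by their mean.

**Main step.** With Z held at its charge, I reckoned 48.1% of Q left in the flask. Letting each lost Q take one Z raised that to 54.6%.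

**Second adduct.** Z + G → X raises the Z price per Q lost. Counting everything past G as two Z, the last teal reading gave a price of 1.47. My reckoning of Q became 56.6%.

**Other losses.** In the ochre run, W from the last reading implied an end Z, and the adducts explained less of the fall by 0.455 M. I assigned that to two Z going to E and scaled it by time to 0.341 M for the flask. Two passes gave W = 48.9 M·h and Q = 58.8%.

**G follows.** Q + Z → G and Z + G → X both run on W, with a fixed selectivity factor between them, so G is tied to Q. Interpolating the teal readings gave G = 24.4%. The tables give Q and G, not X or L, so I left the remaining 16.8% unsplit among X, J, L and D.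

**The result.** The forecast gave Q 60%, G 24.5%, X 10% and L 3%, adding “the split is a guess”. The flask gave Q 58.7%, G 25.1%, X 6.88% and L 2.71%.

    Q + Z → G (k = 3.07 × 10⁻⁶ M⁻¹ s⁻¹)
    2 Z → E (k = 4.19 × 10⁻⁷ M⁻¹ s⁻¹)
    X ⇌ J (K = 1.58, k = 2.83 × 10⁻⁵ s⁻¹)
    Z + X → L (k = 5.13 × 10⁻⁶ M⁻¹ s⁻¹)
    Z + G → X (k = 5.71 × 10⁻⁶ M⁻¹ s⁻¹)
    Z + L → D (k = 9.83 × 10⁻⁷ M⁻¹ s⁻¹)

**What ran.** In the flask, Q + Z → G had half of its turnover up to 30 h by 10.5 h, while Z + G → X had 9.8% of its own turnover up to that time behind it at 6.00 h. At 30.0 h in the flask Z stood at 48.9% of its charge, Q + Z → G took Z 1.3 times as fast as Z + G → X, and X and J, relaxing by X ⇌ J alone with a half-life of 4.17 h, much shorter than the run, held 6.88% and 6.45%. Joining the charge of Z to that end value gives W = 50.3 M·h against my 48.9 M·h, and so a reckoned Q = 57.9%. Left until 20 h, the same charge had Z at 61.8%, which joins to Q = 67.4%; it held 67.4%.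

All runs stem from a simulated flask with made-up constants, noise included.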